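**Quick number.** To the colleague who asked for figures on the new flask at 0.980 equiv: the charges, runs and questions stand below. Amber is the run to read, as it has these equivalents at twice the concentration.

| flask | first end groups | second end groups | remark | time |
|---|---|---|---|---|
| red | 0.40 M | 0.49 equiv | run made earlier |  |
| violet | 0.40 M | 0.73 equiv | run made earlier |  |
| amber | 0.80 M | 0.98 equiv | run made earlier |  |
| flask | 0.40 M | 0.980 equiv |  | 30 h |

| run | time / h | first end groups / % | links / % | side product / % |
|---|---|---|---|---|
| red | 4.00 | 61.9 | 27.2 | 10.2 |
| red | 8.00 | 58.7 | 23.9 | 16.3 |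
| red | 12.0 | 54.5 | 18.4 | 24.5 |
| red | 15.0 | 53.4 | 16.3 | 28.9 |
| red | 20.0 | 54.3 | 15.6 | 31.9 |
| red | 25.0 | 50.8 | 11.0 | 34.3 |
| red | 30.0 | 51.4 | 10.9 | 37.2 |
| violet | 4.00 | 48.3 | 34.5 | 18.2 |
| violet | 8.00 | 42.2 | 28.5 | 30.4 |
| violet | 12.0 | 36.3 | 22.7 | 38.6 |
| violet | 15.0 | 36.4 | 18.6 | 44.0 |
| violet | 20.0 | 34.5 | 17.2 | 48.6 |
| violet | 25.0 | 33.3 | 16.4 | 52.2 |
| violet | 30.0 | 31.0 | 11.7 | 56.2 |
| amber | 6.00 | 27.2 | 25.6 | 50.6 |
| amber | 12.0 | 17.6 | 13.5 | 66.0 |
| amber | 20.0 | 11.4 | 9.8 | 75.7 |
| amber | 25.0 | 9.4 | 9.2 | 81.0 |
| amber | 30.0 | 9.3 | 8.2 | 83.7 |

(readings scatter by 1 percentage point)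

- why nothing more happens at 30 h, or that something still does (forward and back rates have come level / all of the first end groups has reacted / it is still moving / the second end groups has run out first)
- part of the first end groups gone at 30 h
- the links standing at 30 h, as a percentage of the first end groups charged
- the side product standing at 30 h, as a percentage of the first end groups charged

- the analysis behind the earlier runs scatters by 1 percentage point, standard deviation
- the reaction counts as stopped when no species that holds the first end groups changes by six tenths of a point or more over the second half of the time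

**What holds still.** In amber, links over first end groups read 0.941 at 6.00 h and 0.882 at 30.0 h, so the ratio can be frozen at the first reading. Let S be the pool of first end groups plus links, their resting state, as a fraction of the charge. Amber's S reads 52.8 %, then 17.5 %. The inverse of S starts at 1, and its mean hourly rise up to those times reads 0.149 h⁻¹ and 0.157 h⁻¹. The first-order constant reads 0.106 h⁻¹ and 0.0581 h⁻¹, so it does not hold still, and the pool is taken as lost by second order. Such a loss, in fractions of the charge, scales with the concentration, so G = 0.0786 h⁻¹: the drain slope, the hourly rise of the inverse of S at these equivalents and this concentration.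

**Own reckoning.** For 30 h this reckoning puts S in the new flask at 29.8 %. That means side product 70.2 %, links 14.4 % and conversion 84.6 %. Reckoned S falls by 16 percentage points over the second half, so this reckoning has the flask still moving.

**The forecast.** It gives 84 % gone, 13 % links, 71 % side product and "it is still moving", noting “Amber shows side product still rising at this ratio”. Its links stand 1.4 points below this reckoning.

**The result.** The flask gives 85.8 % gone, 13.9 % links and 71.7 % side product, and it is still moving.

    first end groups + second end groups ⇌ links + by-product (K = 1.30, k = 0.0526 M⁻¹ min⁻¹)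
    2 first end groups → self-condensation product (k = 1.47 × 10⁻⁵ M⁻¹ min⁻¹)
    links + by-product → side product (k = 0.0144 M⁻¹ min⁻¹)

**Slope reused.** The flask's S is 28.1 %, against 29.8 % from G. The same flask read at 20 h gets from G a pool of 38.9 %, hence side product 61.1 % and links 18.9 %. That flask stands at 81.5 % gone, 18.5 % links and 62.8 % side product.

The numbers in the tables stem from a simulated flask for substances that don't exist, and the scatter is random.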